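**Assumption:** the SMILES is read as the (2R,3S,5S)-oxolane (2,5-cis, 2,3-trans), the (1E,3E)-diene and the 5-chloro-6,8-dihydroxyisocoumarin.

**Ligand L (new, achiral, catalyst component of step 4):** N-tert-butyl-N-hydroxy-2,2-diphenylacetamide, CC(C)(C)N(O)C(=O)C(c1ccccc1)c1ccccc1.

## Retrosynthetic overview

1. Ring B (pyranone) closes last: the lactone C1–O2 bond comes from acid enol-lactonisation of keto ester 15, with loss of both MOM groups in the same flask.
2. The benzylic C4–C3 bond comes from lithiated toluate 14 and dienyl Weinreb amide 10.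
3. Ring C (oxolane) closes first: the O1–C2 bond comes from hydroxyl-directed epoxidation of trienoate 7 at C6=C7 and 5-endo opening, which sets C2 and C3; C5 comes from (S)-propylene oxide.
4. Trienoate 7 comes from (S)-propylene oxide by vinyl opening, cross-metathesis with crotonaldehyde and a vinylogous Horner–Wadsworth–Emmons reaction.
5. Toluate 13 comes from methyl orsellinate by chlorination and MOM protection; ring A is bought.

## Route

Step 1
Reactants: 1 (S)-propylene oxide; 2 vinylmagnesium bromide
Product: 3 (2S)-pent-4-en-2-ol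
Conditions: CuI (10 mol %), THF, −30 to 0 °C; then aq. NH4Cl
Reagents that add atoms: none
Why: Copper-catalysed SN2 opening of the epoxide by the vinyl Grignard reagent at the unsubstituted carbon keeps the (S)-carbinol of 1 intact, and this centre later becomes C5 of the oxolane.

Step 2
Reactants: 3 (2S)-pent-4-en-2-ol; 4 (E)-but-2-enal (crotonaldehyde, 4 equiv)
Product: 5 (2E,5S)-5-hydroxyhex-2-enal
Conditions: second-generation Hoveyda–Grubbs catalyst RuCl2(H2IMes)(=CH-C6H4-2-OiPr) (2 mol %), CH2Cl2, 40 °C
Reagents that add atoms: none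
Why: Olefin cross-metathesis of the terminal alkene with excess crotonaldehyde gives the (E)-enal under thermodynamic control with loss of propene and does not touch the carbinol centre.

Step 3
Reactants: 5 (2E,5S)-5-hydroxyhex-2-enal; 6 triethyl 4-phosphonocrotonate
Product: 7 ethyl (2E,4E,6E,9S)-9-hydroxydeca-2,4,6-trienoate
Conditions: LiOH·H2O, 4 Å molecular sieves, THF, rt to 50 °C
Reagents that add atoms: none
Why: The vinylogous Horner–Wadsworth–Emmons reaction of the stabilised phosphonocrotonate anion with the enal forms the new C4=C5 bond E-selectively and tolerates the free hydroxyl.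

Step 4
Reactants: 7 ethyl (2E,4E,6E,9S)-9-hydroxydeca-2,4,6-trienoate
Product: 9 ethyl (2E,4E)-5-[(2R,3S,5S)-3-hydroxy-5-methyloxolan-2-yl]penta-2,4-dienoate, via dienyl epoxide 8 (not isolated)
Conditions: VO(OiPr)3 (5 mol %), ligand L (5.5 mol %), tBuOOH (1.2 equiv, in decane), toluene, 0 °C to rt; then CSA (10 mol %), 0 °C
Reagents that add atoms: tert-butyl hydroperoxide, CC(C)(C)OO
Why: Proposed new method: a pentavalent-vanadium alkylperoxo complex carrying one bulky hydroxamate (VO(OiPr)3 and ligand L, 1:1) binds the C9 alkoxide and delivers oxygen only to the homoallylic C6=C7 bond of the conjugated trienoate through the chair transition state known for vanadium-catalysed epoxidation of homoallylic alcohols, in which the C9 methyl sits equatorial and the ligand bulk penalises the axial alternative, so the 1,3-syn (6S,7S)-epoxide 8 forms; CSA then triggers 5-endo-tet opening at the dienyl-activated C6 by the same hydroxyl with inversion (anti addition across the E-alkene), which closes the oxolane and sets C2 (R) and C3 (S) trans to each other and C2 cis to the C5 methyl; the closest known reaction types are VO(acac)2/tBuOOH epoxidation of homoallylic alcohols and acid-catalysed endo cyclisation of hydroxy vinyl epoxides, neither shown on a conjugated trienoate or as a one-flask oxidative cycloetherification with a hydroxamate-tuned catalyst.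

Step 5
Reactants: 9 ethyl (2E,4E)-5-[(2R,3S,5S)-3-hydroxy-5-methyloxolan-2-yl]penta-2,4-dienoate
Product: 10 (2E,4E)-5-[(2R,3S,5S)-3-hydroxy-5-methyloxolan-2-yl]-N-methoxy-N-methylpenta-2,4-dienamide
Conditions: MeNH(OMe)·HCl (2 equiv), iPrMgCl (5 equiv), THF, −20 to 0 °C; then aq. NH4Cl
Reagents that add atoms: N,O-dimethylhydroxylamine hydrochloride, CNOC.Cl
Why: Weinreb amide formation by magnesium amide aminolysis of the ester is a 1,2-acyl substitution that leaves the diene and all three stereocentres untouched, the hydroxyl being carried as its magnesium alkoxide.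

Step 6
Reactants: 11 methyl 2,4-dihydroxy-6-methylbenzoate (methyl orsellinate)
Product: 12 methyl 3-chloro-4,6-dihydroxy-2-methylbenzoate
Conditions: SO2Cl2 (1.05 equiv), Et2O, 0 °C to rt
Reagents that add atoms: sulfuryl chloride, O=S(=O)(Cl)Cl
Why: Electrophilic aromatic chlorination goes to C5 of the orsellinate (para to the hydrogen-bonded 2-OH and ortho to the 4-OH), the usual halogenation site of 2,4-dihydroxybenzoates, which gives the 3-chloro-2-methyl pattern.

Step 7
Reactants: 12 methyl 3-chloro-4,6-dihydroxy-2-methylbenzoate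
Product: 13 methyl 3-chloro-4,6-bis(methoxymethoxy)-2-methylbenzoate
Conditions: NaH (2.4 equiv), MOMCl (2.4 equiv), DMF, 0 °C to rt
Reagents that add atoms: chloromethyl methyl ether, COCCl
Why: Williamson-type O-alkylation of both phenoxides masks the acidic protons for the lateral lithiation and gives acetals that come off in the last acid step.

Step 8
Reactants: 13 methyl 3-chloro-4,6-bis(methoxymethoxy)-2-methylbenzoate (2.5 equiv); 10 (2E,4E)-5-[(2R,3S,5S)-3-hydroxy-5-methyloxolan-2-yl]-N-methoxy-N-methylpenta-2,4-dienamide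
Product: 15 methyl 3-chloro-2-[(3E,5E)-6-[(2R,3S,5S)-3-hydroxy-5-methyloxolan-2-yl]-2-oxohexa-3,5-dien-1-yl]-4,6-bis(methoxymethoxy)benzoate, via lithiated toluate 14 (not isolated)
Conditions: LiN(iPr)2 (2.5 equiv), THF, −78 °C; then 10, −78 °C, 15 min; AcOH quench at −78 °C
Reagents that add atoms: none
Why: Lateral lithiation of the o-toluate gives a benzylic anion that acylates 1,2 on the Weinreb amide through a chelated tetrahedral intermediate that stops over-addition, forming the C4–C3 bond without touching the stereocentres, the excess anion first turning the hydroxyl of 10 into its lithium alkoxide.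

Step 9
Reactants: 15 methyl 3-chloro-2-[(3E,5E)-6-[(2R,3S,5S)-3-hydroxy-5-methyloxolan-2-yl]-2-oxohexa-3,5-dien-1-yl]-4,6-bis(methoxymethoxy)benzoate
Product: 17 5-chloro-6,8-dihydroxy-3-[(1E,3E)-4-[(2R,3S,5S)-3-hydroxy-5-methyloxolan-2-yl]buta-1,3-dien-1-yl]-1H-isochromen-1-one, via diphenol keto ester 16 (not isolated)
Conditions: TsOH·H2O (0.5 equiv), MeOH–THF 3:1, 45 °C
Reagents that add atoms: none
Why: Acid-catalysed acetal exchange with methanol removes both MOM groups and the enol of the benzylic ketone then acylates on oxygen at the neighbouring ester (enol lactonisation), forming the lactone C–O bond of ring B, driven by the conjugation of the isocoumarin, under conditions too mild to ionise the allylic ether of the oxolane.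

## Compound list

1 | (S)-propylene oxide, (2S)-2-methyloxirane | C[C@H]1CO1 | starting material
2 | vinylmagnesium bromide | C=C[Mg]Br | starting material
3 | (2S)-pent-4-en-2-ol | C[C@H](O)CC=C | intermediate
4 | (E)-but-2-enal (crotonaldehyde) | C/C=C/C=O | starting material
5 | (2E,5S)-5-hydroxyhex-2-enal | C[C@H](O)C/C=C/C=O | intermediate
6 | triethyl 4-phosphonocrotonate, ethyl (2E)-4-(diethoxyphosphoryl)but-2-enoate | CCOC(=O)/C=C/CP(=O)(OCC)OCC | starting material
7 | ethyl (2E,4E,6E,9S)-9-hydroxydeca-2,4,6-trienoate | C[C@H](O)C/C=C/C=C/C=C/C(=O)OCC | intermediate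
8 | ethyl (2E,4E)-5-[(2S,3S)-3-[(2S)-2-hydroxypropyl]oxiran-2-yl]penta-2,4-dienoate | C[C@H](O)C[C@@H]1O[C@H]1/C=C/C=C/C(=O)OCC | intermediate (not isolated)
9 | ethyl (2E,4E)-5-[(2R,3S,5S)-3-hydroxy-5-methyloxolan-2-yl]penta-2,4-dienoate | C[C@H]1C[C@H](O)[C@@H](/C=C/C=C/C(=O)OCC)O1 | intermediate
10 | (2E,4E)-5-[(2R,3S,5S)-3-hydroxy-5-methyloxolan-2-yl]-N-methoxy-N-methylpenta-2,4-dienamide | C[C@H]1C[C@H](O)[C@@H](/C=C/C=C/C(=O)N(C)OC)O1 | intermediate
11 | methyl 2,4-dihydroxy-6-methylbenzoate (methyl orsellinate) | COC(=O)c1c(C)cc(O)cc1O | starting material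
12 | methyl 3-chloro-4,6-dihydroxy-2-methylbenzoate | COC(=O)c1c(C)c(Cl)c(O)cc1O | intermediate
13 | methyl 3-chloro-4,6-bis(methoxymethoxy)-2-methylbenzoate | COCOc1cc(OCOC)c(C(=O)OC)c(C)c1Cl | intermediate
14 | methyl 3-chloro-2-(lithiomethyl)-4,6-bis(methoxymethoxy)benzoate (lithiated toluate) | COCOc1cc(OCOC)c(C(=O)OC)c(C[Li])c1Cl | intermediate (not isolated)
15 | methyl 3-chloro-2-[(3E,5E)-6-[(2R,3S,5S)-3-hydroxy-5-methyloxolan-2-yl]-2-oxohexa-3,5-dien-1-yl]-4,6-bis(methoxymethoxy)benzoate | C[C@H]1C[C@H](O)[C@@H](/C=C/C=C/C(=O)Cc2c(Cl)c(OCOC)cc(OCOC)c2C(=O)OC)O1 | intermediate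
16 | methyl 3-chloro-4,6-dihydroxy-2-[(3E,5E)-6-[(2R,3S,5S)-3-hydroxy-5-methyloxolan-2-yl]-2-oxohexa-3,5-dien-1-yl]benzoate | C[C@H]1C[C@H](O)[C@@H](/C=C/C=C/C(=O)Cc2c(Cl)c(O)cc(O)c2C(=O)OC)O1 | intermediate (not isolated)
17 | 5-chloro-6,8-dihydroxy-3-[(1E,3E)-4-[(2R,3S,5S)-3-hydroxy-5-methyloxolan-2-yl]buta-1,3-dien-1-yl]-1H-isochromen-1-one | C[C@H]1C[C@H](O)[C@@H](/C=C/C=C/c2cc3c(Cl)c(O)cc(O)c3c(=O)o2)O1 | target

## Step count and risks

Total steps: 9. Longest linear sequence: 7 (steps 1, 2, 3, 4, 5, 8, 9).

**Step 4 (proposed new oxidative cycloetherification).** The risks are low rate on the electron-poor triene, an insufficient 1,3-syn preference for the E-alkene, and over-oxidation. The fallback uses known chemistry, sets out from 7 and comes back at 9. Trienoate 7 is epoxidised at its most electron-rich C6=C7 bond under reagent control with the enantiomer of the fructose-derived Shi ketone (made from L-sorbose; 30 mol %), KHSO5 (as Oxone, 2KHSO5·KHSO4·K2SO4), K2CO3 and Bu4NHSO4 in MeCN–dimethoxymethane/aqueous buffer at 0 °C. The D-fructose ketone gives (R,R)-epoxides from trans-alkenes, so its enantiomer gives the (6S,7S)-epoxide 8, which is now isolated. CSA (10 mol %) in CH2Cl2 at 0 °C then effects the 5-endo opening with inversion to 9. This way makes no compound outside the list: none F0.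

**Step 8 (toluate acylation).** The risks are conjugate addition to the dienamide and deprotonation at the oxolane C2–H. The fallback sets out from 10 and 13 and comes back at 15. Amide 10 is reduced with iBu2AlH (THF, −78 °C) to (2E,4E)-5-[(2R,3S,5S)-3-hydroxy-5-methyloxolan-2-yl]penta-2,4-dienal F1. Lithiated toluate 14 (from 13 and LiN(iPr)2, −78 °C) adds 1,2 to the aldehyde, and a cold AcOH quench keeps the adduct open as methyl 3-chloro-2-[(3E,5E)-2-hydroxy-6-[(2R,3S,5S)-3-hydroxy-5-methyloxolan-2-yl]hexa-3,5-dien-1-yl]-4,6-bis(methoxymethoxy)benzoate F2 (both epimers at the new carbinol). MnO2 in CH2Cl2 oxidises only the dienylic alcohol and gives ketone 15.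

**Step 9 (one-flask MOM removal and lactonisation).** The risks are incomplete ring closure and acid damage at the dienyl ether. The fallback sets out from 15 and comes back at 17. Ring B is closed first under base: DBU in toluene at 60 °C lets the enolate oxygen attack the ester, giving 5-chloro-3-[(1E,3E)-4-[(2R,3S,5S)-3-hydroxy-5-methyloxolan-2-yl]buta-1,3-dien-1-yl]-6,8-bis(methoxymethoxy)-1H-isochromen-1-one F3, which is isolated. The MOM groups are then removed without protic acid by ZnBr2 and n-PrSH in CH2Cl2 at 0 °C, which gives 17.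

Further compounds
F0 | step 4 | none | none
F1 | step 8 | (2E,4E)-5-[(2R,3S,5S)-3-hydroxy-5-methyloxolan-2-yl]penta-2,4-dienal | C[C@H]1C[C@H](O)[C@@H](/C=C/C=C/C=O)O1
F2 | step 8 | methyl 3-chloro-2-[(3E,5E)-2-hydroxy-6-[(2R,3S,5S)-3-hydroxy-5-methyloxolan-2-yl]hexa-3,5-dien-1-yl]-4,6-bis(methoxymethoxy)benzoate (both carbinol epimers) | C[C@H]1C[C@H](O)[C@@H](/C=C/C=C/C(O)Cc2c(Cl)c(OCOC)cc(OCOC)c2C(=O)OC)O1
F3 | step 9 | 5-chloro-3-[(1E,3E)-4-[(2R,3S,5S)-3-hydroxy-5-methyloxolan-2-yl]buta-1,3-dien-1-yl]-6,8-bis(methoxymethoxy)-1H-isochromen-1-one | C[C@H]1C[C@H](O)[C@@H](/C=C/C=C/c2cc3c(Cl)c(OCOC)cc(OCOC)c3c(=O)o2)O1
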